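## Structural features

The target is a 1H-indole: a benzene ring fused to a pyrrole ring through the C3a–C7a bond, with no side chain and no stereocentre. It carries three bromine atoms, two on the adjacent pyrrole carbons C2 and C3 and one on the benzene ring at C7, next to the ring-fusion carbon that bears N1; the nitrogen is unsubstituted. The fragile part is the 2,3-dibromo-1H-pyrrole unit. A 2-bromoindole with a free N–H is an enamine-like halide that is easily oxidised or hydrolysed towards an oxindole, can lose or shift bromine in acid, and darkens in light and air. The real difficulty is therefore placing three bromines and only three. Brominating an unprotected indole releases HBr beside the labile product and can reach C5 and C6, so the dibromopyrrole is best made N-protected and uncovered last under mild, non-acidic, non-reducing conditions. The C7 bromine sits ortho to nitrogen and can be bought in place in an ortho-bromoaniline. The key step exploits the fact that C2 and C3 both bear bromine: the C3–C2–Br unit is read as a bromoethynyl group on C3a, ortho to the nitrogen on C7a, and N1 plus a second bromine are added across that triple bond to close the pyrrole ring.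

## Logic of the disconnections

10 back to 8: no skeletal bond is cut; the N1–H bond is replaced by an N1–S bond to an arenesulfonyl group. The reason is that an electron-poor nitrogen stabilises the dibromopyrrole and is what the ring closure needs anyway. The gain is that the labile unit stays masked until the last operation. The demand is a cleavage by a nucleophile at sulfur, without reduction (three C–Br bonds) and without acid; the stage between cleavage and quench is 9.

8 back to 6 and 7: the N1–C2 bond and the C3–Br bond are cut, which opens the pyrrole ring to a 1-bromoalkyne ortho to a sulfonamide. This is the strategic cut, because it removes the ring and one bromine together and leaves the C2 bromine on the alkyne terminus. The gain is an acyclic, easily assembled arene. The demand is an anti addition of nitrogen and electrophilic bromine (from 7) across the triple bond in the 5-endo-dig sense, ahead of simple addition to the alkyne and of ring bromination.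

6 back to 5: the C(sp)–Br bond is cut and replaced by a C(sp)–Si bond. The silylalkyne is the stable form in which the two-carbon unit is introduced, and direct silicon-to-bromine exchange avoids handling the free terminal alkyne. The demand is that the electrophilic bromine goes to the alkyne terminus and not to nitrogen or the arene, and that the silver catalyst does not close the ring prematurely.

5 back to 3 and 4: the N–S bond is cut. Sulfonylation is placed after the cross-coupling because ortho-alkynyl sulfonanilides tend to cyclise under palladium and copper catalysis, whereas the free aniline couples cleanly. The demand is mono-sulfonylation of a hindered, weakly nucleophilic aniline with two ortho substituents.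

3 back to 1 and 2: the aryl–alkynyl bond (the future C3a–C3 bond) is cut. This reduces the problem to two commercial materials, and the C7 bromine is carried in from 1. The demand is a coupling that takes the C–I bond and leaves the C–Br bond alone, which means a mild catalyst at room temperature.

## Other disconnections considered

Alternative 1: The cut takes the benzene ring apart at C3a–C7a and C4–C5, so that C4 to C7 and both fusion carbons come from a 2-amidofuran carrying a butenyl chain on nitrogen, tert-butyl (3-bromofuran-2-yl)(but-3-en-1-yl)carbamate A2.
- Forward key step: A2 would be heated in toluene. The intramolecular [4+2] addition gives an oxygen-bridged adduct, the carbamate nitrogen opens the bridge, and loss of water aromatises the six-membered ring to tert-butyl 7-bromoindoline-1-carboxylate A1.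
- In its favour: the bromine on furan C3 can only end at C7. The step is thermal and reagent-free, and amidofuran cycloadditions of this kind are well established for indolines. On method risk it is the better of the two plans, since step 4 extends a known reaction to an untested alkyne class.
- Against it here: it builds a benzene ring that can be bought with the bromine in place (1; 7-bromo-1H-indole A3 is itself commercial). A2 needs several steps of its own and amidofurans are sensitive. After the key step the carbamate must be removed, the indoline dehydrogenated to A3, and both pyrrole bromines put on by electrophilic bromination of an N–H indole, the operation that releases HBr beside the labile product and may over-brominate.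
- Comparison: on regiocontrol at C7 the plans are equal. Mechanistically the cycloaddition closes two rings but sets none of the pyrrole C–Br bonds, whereas step 4 closes one ring and sets C3–Br with C2–Br already present. On step count it needs roughly eight or nine operations against five.

Alternative 2: The cut is at N1–C7a and C7–Br, leading back to N-allyl-2-(3-fluorophenyl)ethan-1-amine A5.
- Forward key step: an excess of a strong alkyllithium base would remove the N–H proton and the ring proton between fluorine and the side chain. Loss of LiF gives the aryne across C7–C7a, the lithium amide adds at C7a to close the five-membered ring, and the C7 aryllithium is trapped by a positive-bromine donor to give 1-allyl-7-bromoindoline A4.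
- In its favour: two bonds at the arene form in one flask from a cheap fluoroarene, and the bromine position follows from the mechanism. In making the C7–Br bond rather than buying it, its key step achieves more at the benzene ring than step 4 does; on that point it is the better.
- Against it here: the ring lithiation must occur at the more hindered position between fluorine and the chain and not on the other side of fluorine, where the aryne cannot be reached by the tether. It needs a pyrophoric base at low temperature. The allyl group must come off with zerovalent palladium in the presence of an aryl bromide, the indoline must be oxidised to A3, and the two pyrrole bromines are again left to a late bromination of a free indole.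
- Comparison: since 1 already contains the C7 bromine, the strength of this plan counts for little with this target, while its weakness, the unprotected dibromination at the end, is what the chosen plan avoids. Its step count is about six or seven against five, and the chosen route uses no organolithium reagent.

Alternative 3: The cut is at C3–C3a and N1–C2 in the Fischer sense, leading back to the pyruvate-derived arylhydrazone ethyl 2-[2-(2-bromophenyl)hydrazinylidene]propanoate A7.
- Forward key step: in a hot dehydrating acid the ene-hydrazine tautomer of A7 would undergo the [3,3] shift that makes C3–C3a and breaks N–N. The freed aniline nitrogen then closes on the iminium carbon with loss of ammonia to give ethyl 7-bromo-1H-indole-2-carboxylate A6.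
- In its favour: it uses cheap materials and no metal, is easy to scale, and only one ortho position is free, so only the 7-bromo isomer can form. In robustness and precedent it is the better of the two plans.
- Against it here: the C2 ester is only a handle and costs a saponification and a hot decarboxylation to reach A3. Ortho-halogenated hydrazones are known to be among the less well-behaved Fischer substrates. The endgame is once more the C3 and C2 bromination of an N–H indole.
- Comparison: in step count the two plans are about equal (five to six against five), and regiocontrol at C7 is equal. The difference is mechanistic: the Fischer step sets no C–Br bond and ends with bromination of the unprotected heterocycle, whereas step 4 delivers the 2,3-dibromopyrrole already protected on nitrogen.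

Key step: step 4

Remark on the chemistry: the atom mapping of 6 onto 8 was checked (aniline carbon to C7a, its bromine-bearing neighbour to C7, its alkynyl-bearing neighbour to C3a, alkyne carbons to C3 and C2) and no structure needs correction. One point is added to the design: the cell in step 4 contains one equivalent of acetic acid as the cathodic proton source. Without it, one equivalent of hydroxide per molecule would build up and could attack the N-sulfonyl group of 8. The bonds formed are unchanged.

## Route

Step 1
Reactants: 1 2-bromo-6-iodoaniline; 2 ethynyltrimethylsilane
Product: 3 2-bromo-6-[(trimethylsilyl)ethynyl]aniline
Conditions: PdCl2(PPh3)2 (2 mol%), CuI (4 mol%), Et3N, THF, rt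
Reagents that add atoms: none
Why: Sonogashira coupling; zerovalent palladium formed from the divalent precatalyst inserts into C–I far faster than into C–Br at room temperature, so the future C7 bromine is kept, and the free amino group and the silylalkyne are inert under these conditions.

Step 2
Reactants: 3 2-bromo-6-[(trimethylsilyl)ethynyl]aniline; 4 4-methylbenzenesulfonyl chloride
Product: 5 N-{2-bromo-6-[(trimethylsilyl)ethynyl]phenyl}-4-methylbenzenesulfonamide
Conditions: TsCl (1.3 equiv), pyridine, 60 °C
Reagents that add atoms: none
Why: N-sulfonylation of a primary aniline with pyridine as base and nucleophilic catalyst; the two ortho substituents slow the reaction (hence gentle warming) but also disfavour a second sulfonylation, and the silylalkyne does not react.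

Step 3
Reactants: 5 N-{2-bromo-6-[(trimethylsilyl)ethynyl]phenyl}-4-methylbenzenesulfonamide
Product: 6 N-[2-bromo-6-(bromoethynyl)phenyl]-4-methylbenzenesulfonamide
Conditions: NBS (1.1 equiv), AgNO3 (10 mol%), acetone, rt, dark
Reagents that add atoms: N-bromosuccinimide, O=C1CCC(=O)N1Br
Why: Silver-catalysed desilylative bromination of a trimethylsilylalkyne (ipso exchange of silicon for bromine at the sp carbon); the sulfonanilide ring is too deactivated for ring bromination under these neutral conditions, and the free terminal alkyne is never isolated.

Step 4
Reactants: 6 N-[2-bromo-6-(bromoethynyl)phenyl]-4-methylbenzenesulfonamide; 7 sodium bromide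
Product: 8 2,3,7-tribromo-1-(4-methylbenzenesulfonyl)-1H-indole
Conditions: NaBr (2.0 equiv), AcOH (1.2 equiv), MeCN/H2O 9:1, undivided cell, graphite anode, Pt cathode, constant current 10 mA until 6 is consumed (theory 2 F/mol), rt; then aq Na2S2O3
Reagents that add atoms: none
Why: Proposed new method: the closest known reaction type is the electrophilic bromocyclization of N-sulfonyl 2-alkynylanilines to 3-bromoindoles with anodically generated bromine, and the untested element is a 1-bromoalkyne in place of a carbon-substituted alkyne. Bromide is oxidised at graphite to bromine while platinum reduces the protons of acetic acid to hydrogen, which leaves acetate as the only base in the cell. Bromine forms a π-complex or bridged bromirenium ion on the triple bond, and the sulfonamide nitrogen, deprotonated in equilibrium by acetate, attacks the bromine-bearing carbon anti to it (N1–C2) while the new bromine stays on the aryl-bearing carbon (C3–Br). The one ring that forms closes in the 5-endo-dig mode, because attack at the aryl-bearing carbon would be a 4-exo-dig closure that the ortho geometry rules out. No stereocentre is formed. The step needs ring closure to win over addition of bromide or water across the activated alkyne, which the intramolecular nitrogen nucleophile and the low standing concentration of electrogenerated bromine should secure. It also needs the benzene ring and the C–Br bonds to stay untouched, which the deactivating sulfonyl group and C7 bromine and the low overpotential of proton reduction on platinum should secure.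

Step 5
Reactants: 8 2,3,7-tribromo-1-(4-methylbenzenesulfonyl)-1H-indole
Product: 10 2,3,7-tribromo-1H-indole, via tetrabutylammonium indolide 9 (not isolated)
Conditions: Bu4NF (2.0 equiv), THF, 0 °C to rt, argon, dark; then aq NH4Cl
Reagents that add atoms: none
Why: Nucleophilic N-desulfonylation of an N-sulfonylindole by fluoride at sulfur; the tribromoindolide is a good leaving group and its departure relieves the crowding between the sulfonyl group and the C2 and C7 bromines, the conditions are neither reducing nor acidic so the three C–Br bonds survive, and the sulfonyl fluoride formed cannot alkylate the indolide.

## Compound list

1 | 2-bromo-6-iodoaniline | Nc1c(Br)cccc1I | starting material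
2 | ethynyltrimethylsilane | C#C[Si](C)(C)C | starting material
3 | 2-bromo-6-[(trimethylsilyl)ethynyl]aniline | C[Si](C)(C)C#Cc1cccc(Br)c1N | intermediate
4 | 4-methylbenzenesulfonyl chloride | Cc1ccc(cc1)S(Cl)(=O)=O | starting material
5 | N-{2-bromo-6-[(trimethylsilyl)ethynyl]phenyl}-4-methylbenzenesulfonamide | Cc1ccc(cc1)S(=O)(=O)Nc1c(Br)cccc1C#C[Si](C)(C)C | intermediate
6 | N-[2-bromo-6-(bromoethynyl)phenyl]-4-methylbenzenesulfonamide | Cc1ccc(cc1)S(=O)(=O)Nc1c(Br)cccc1C#CBr | intermediate
7 | sodium bromide | [Na+].[Br-] | starting material
8 | 2,3,7-tribromo-1-(4-methylbenzenesulfonyl)-1H-indole | Cc1ccc(cc1)S(=O)(=O)n1c(Br)c(Br)c2cccc(Br)c21 | intermediate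
9 | tetrabutylammonium 2,3,7-tribromoindol-1-ide | CCCC[N+](CCCC)(CCCC)CCCC.Brc1[n-]c2c(Br)cccc2c1Br | intermediate
10 | 2,3,7-tribromo-1H-indole | Brc1[nH]c2c(Br)cccc2c1Br | target

## Step count and least certain steps

Total step count: 5. Longest linear sequence: 5 steps (1 to 3 to 5 to 6 to 8 to 10).

Step 4 (key step, proposed new method). The most likely failure is delivery of bromine with the wrong polarity. A 1-bromoalkyne is polarised so that positive charge prefers the aryl-bearing carbon, which the nitrogen cannot reach. Bromine could therefore add at the bromine-bearing terminus and be followed by capture of bromide or water at the aryl-bearing carbon (addition or oxy-bromination of the alkyne) instead of ring closure. The electron-poor alkyne may also be activated so slowly that bromine accumulates. Fallback with known chemistry, setting out from 6: the ring closure and the bromination are separated. Treatment of 6 with Cs2CO3 in DMF at 60 °C should effect the base-promoted 5-endo-dig addition of the sulfonamide to the alkyne, a known reaction type for ortho-alkynyl sulfonanilides, to give 2,7-dibromo-1-(4-methylbenzenesulfonyl)-1H-indole F1. Electrophilic substitution of F1 at C3 with Br2 in CH2Cl2 at 0 °C, the usual site of bromination of N-sulfonylindoles, then rejoins the route at 8. If the nitrogen adds to the alkyne before bromine arrives during the electrolysis itself, the same intermediate F1 would be expected to be brominated in the cell and converge on 8.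

Step 3. The most likely failure is silver-promoted closure of the sulfonamide nitrogen onto the alkyne, or bromination at nitrogen, before the silicon is exchanged; the N–H group sits next to a silver-activated triple bond. Fallback, setting out from 5: the silver is avoided and the bromine is delivered to a preformed acetylide at low temperature. K2CO3 in MeOH at rt should remove the silyl group to give N-(2-bromo-6-ethynylphenyl)-4-methylbenzenesulfonamide F2. Double deprotonation with LiN(SiMe3)2 (2.2 equiv) in THF at −78 °C gives the dilithium salt of F2 at nitrogen and the alkyne terminus F3 (not isolated), whose acetylide carbon is brominated by NBS (1.05 equiv) at −78 °C; an acetic acid quench rejoins the route at 6.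

Step 5. The most likely failure is slow attack of fluoride at a sulfur atom shielded by the C2 and C7 bromines, which gives time for substitution at C2 or for degradation of the freed indolide (oxidation, hydrolytic loss of the C2 bromine) before and during isolation. Fallback, setting out from 3: the nitrogen is carried through with a sulfonyl group that fluoride removes at a remote silicon atom instead of at sulfur. Aniline 3 with 2-(trimethylsilyl)ethanesulfonyl chloride in pyridine should give N-{2-bromo-6-[(trimethylsilyl)ethynyl]phenyl}-2-(trimethylsilyl)ethane-1-sulfonamide F4. NBS with catalytic AgNO3 gives N-[2-bromo-6-(bromoethynyl)phenyl]-2-(trimethylsilyl)ethane-1-sulfonamide F5, and the electrolysis of step 4 gives 2,3,7-tribromo-1-{[2-(trimethylsilyl)ethyl]sulfonyl}-1H-indole F6. Bu4NF in THF at rt then triggers fragmentation to fluorotrimethylsilane, ethene and sulfur dioxide, which rejoins the route at 9 and, after the NH4Cl quench, at 10.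

Step 2. The most likely failure is sluggish sulfonylation of the electron-poor aniline with two ortho substituents. Forcing conditions could then cause loss of the silyl group, closure onto the alkyne or a second sulfonylation. Fallback, setting out from 1: the order of the first two steps is reversed so that the forcing step is run before the alkyne is present. Aniline 1 with 4 in pyridine at 80 °C should give N-(2-bromo-6-iodophenyl)-4-methylbenzenesulfonamide F7 (any doubly sulfonylated material can be cut back with mild hydroxide). Sonogashira coupling of F7 with 2 under the conditions of step 1, kept at room temperature to avoid palladium- or copper-induced ring closure, rejoins the route at 5.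

## Further compounds

F1 | step 4 | 2,7-dibromo-1-(4-methylbenzenesulfonyl)-1H-indole | Cc1ccc(cc1)S(=O)(=O)n1c(Br)cc2cccc(Br)c21
F2 | step 3 | N-(2-bromo-6-ethynylphenyl)-4-methylbenzenesulfonamide | Cc1ccc(cc1)S(=O)(=O)Nc1c(Br)cccc1C#C
F3 | step 3 | dilithium salt of F2 (sulfonamide nitrogen and alkyne terminus deprotonated) | [Li+].[Li+].Cc1ccc(cc1)S(=O)(=O)[N-]c1c(Br)cccc1C#[C-]
F4 | step 5 | N-{2-bromo-6-[(trimethylsilyl)ethynyl]phenyl}-2-(trimethylsilyl)ethane-1-sulfonamide | C[Si](C)(C)CCS(=O)(=O)Nc1c(Br)cccc1C#C[Si](C)(C)C
F5 | step 5 | N-[2-bromo-6-(bromoethynyl)phenyl]-2-(trimethylsilyl)ethane-1-sulfonamide | C[Si](C)(C)CCS(=O)(=O)Nc1c(Br)cccc1C#CBr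
F6 | step 5 | 2,3,7-tribromo-1-{[2-(trimethylsilyl)ethyl]sulfonyl}-1H-indole | C[Si](C)(C)CCS(=O)(=O)n1c(Br)c(Br)c2cccc(Br)c21
F7 | step 2 | N-(2-bromo-6-iodophenyl)-4-methylbenzenesulfonamide | Cc1ccc(cc1)S(=O)(=O)Nc1c(Br)cccc1I
A1 | alternative 1 | tert-butyl 7-bromoindoline-1-carboxylate | CC(C)(C)OC(=O)N1CCc2cccc(Br)c21
A2 | alternative 1 | tert-butyl (3-bromofuran-2-yl)(but-3-en-1-yl)carbamate | CC(C)(C)OC(=O)N(CCC=C)c1occc1Br
A3 | alternative 1 | 7-bromo-1H-indole | Brc1cccc2cc[nH]c12
A4 | alternative 2 | 1-allyl-7-bromoindoline | C=CCN1CCc2cccc(Br)c21
A5 | alternative 2 | N-allyl-2-(3-fluorophenyl)ethan-1-amine | C=CCNCCc1cccc(F)c1
A6 | alternative 3 | ethyl 7-bromo-1H-indole-2-carboxylate | CCOC(=O)c1cc2cccc(Br)c2[nH]1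
A7 | alternative 3 | ethyl 2-[2-(2-bromophenyl)hydrazinylidene]propanoate (either C=N isomer) | CCOC(=O)C(C)=NNc1ccccc1Br
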